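**Strategy.** The 20-membered lactone is closed at C4–C5, the bond joining the C4 carbinol to the C5–C6 oxirane, and not at the ester. This 2,3-epoxy alcohol triad, flanked by the C2=C3 Z-enoate, is read as an E-allylic alcohol: a linear ester bearing an (E)-vinyl iodide (C5=C6) and a 4-oxobut-2-ynoate (C1–C4) undergoes a ligand-controlled Nozaki–Hiyama–Kishi macrocyclisation that forms the ring, sets C4 and fixes the E-alkene; reagent-controlled epoxidation and final alkyne semi-reduction (latent Z-enoate) complete the target. The all-syn C19/C21/C23 triol arises from a dithiane linchpin union of two enantiopure epoxides and a syn-selective reduction.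

Key step: step 14

Assumption: in step 14 the (S)-configured oxazoline–sulfonamide ligand is assumed to steer the alkenyl group to the aldehyde face that gives the (4S) carbinol; should a test coupling show the opposite sense, its (R) antipode is used with nothing else changed.

Atom numbering follows the macrolide (C1 = lactone carbonyl, C19 = lactone carbinol, C20–C24 = side chain).

Step 1
Reactants: 1 (triisopropylsilyl)acetylene; 2 1,11-dibromoundecane
Product: 4 (13-bromotridec-1-yn-1-yl)triisopropylsilane, via lithium (triisopropylsilyl)acetylide 3 (not isolated)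
Conditions: n-BuLi, THF, −78 °C; then 2 (3 equiv), DMPU, −78 °C → rt
Reagents that add atoms: none
Why: SN2 alkylation of a lithium acetylide by a primary bromide, kept to mono-substitution by the excess of the dibromide.

Step 2
Reactants: 4 (13-bromotridec-1-yn-1-yl)triisopropylsilane; 5 (S)-epichlorohydrin
Product: 7 (2S)-1-chloro-16-(triisopropylsilyl)hexadec-15-yn-2-ol, via alkylmagnesium bromide 6 (not isolated)
Conditions: Mg, THF, rt; then CuI (10 mol%), 5, −40 → 0 °C; aq. NH4Cl
Reagents that add atoms: none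
Why: Copper-catalysed Grignard opening of the epoxide at its unsubstituted carbon, which leaves the future C19 stereocentre of 5 untouched.

Step 3
Reactants: 7 (2S)-1-chloro-16-(triisopropylsilyl)hexadec-15-yn-2-ol
Product: 8 (2S)-2-[14-(triisopropylsilyl)tetradec-13-yn-1-yl]oxirane
Conditions: K2CO3, MeOH, rt
Reagents that add atoms: none
Why: Intramolecular Williamson etherification of the chlorohydrin, in which no bond to the stereocentre is broken and the hindered C-silyl alkyne survives.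

Step 4
Reactants: 8 (2S)-2-[14-(triisopropylsilyl)tetradec-13-yn-1-yl]oxirane; 9 2-(tert-butyldimethylsilyl)-1,3-dithiane; 10 (R)-propylene oxide
Product: 14 (2R)-1-{2-[(2S)-2-(tert-butyldimethylsilyloxy)-16-(triisopropylsilyl)hexadec-15-yn-1-yl]-1,3-dithian-2-yl}propan-2-ol, via lithiated silyl dithiane 11 (not isolated), via lithium alkoxide adduct 12 (not isolated), via Brook-rearranged dithianyl lithium 13 (not isolated)
Conditions: 9, t-BuLi, Et2O, −78 → −45 °C; 8, −78 → −25 °C; then 10, THF/HMPA, −78 °C → rt; aq. NH4Cl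
Reagents that add atoms: none
Why: Three-component dithiane linchpin coupling with anion relay (epoxide opening at CH2, solvent-triggered 1,4-Brook shift of silicon from carbon to the C19 oxygen, second epoxide opening), with C19 and C23 carried in unchanged from 8 and 10 and the two hydroxyls differentiated in the same flask.

Step 5
Reactants: 14 the dithiane from step 4
Product: 15 (2R,6S)-6-(tert-butyldimethylsilyloxy)-2-hydroxy-20-(triisopropylsilyl)icos-19-yn-4-one
Conditions: PhI(OCOCF3)2, MeCN/H2O (9:1), 0 °C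
Reagents that add atoms: water, O
Why: Oxidative dithiane hydrolysis with a hypervalent iodine reagent unmasks the C21 ketone without touching the silyl ether or the silyl alkyne.

Step 6
Reactants: 15 the β-hydroxy ketone
Product: 16 (2R,4R,6S)-6-(tert-butyldimethylsilyloxy)-20-(triisopropylsilyl)icos-19-yne-2,4-diol
Conditions: Et2BOMe, THF/MeOH (4:1), −78 °C; NaBH4; then MeOH azeotrope
Reagents that add atoms: none
Why: Narasaka–Prasad reduction, in which the boron chelate between the C23 hydroxyl and the C21 ketone is attacked axially by external hydride, should set C21 syn to C23.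

Step 7
Reactants: 16 the syn-1,3-diol
Product: 17 tert-butyldimethyl{[(2S)-1-[(4R,6R)-2,2,6-trimethyl-1,3-dioxan-4-yl]-16-(triisopropylsilyl)hexadec-15-yn-2-yl]oxy}silane
Conditions: 2,2-dimethoxypropane, PPTS (cat.), CH2Cl2, rt
Reagents that add atoms: 2,2-dimethoxypropane, COC(C)(C)OC
Why: Acid-catalysed transketalisation gives the six-membered acetonide of the syn-1,3-diol, leaving only the C19 oxygen under silicon.

Step 8
Reactants: 17 the acetonide
Product: 18 (2S)-1-[(4S,6R)-2,2,6-trimethyl-1,3-dioxan-4-yl]hexadec-15-yn-2-ol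
Conditions: TBAF, THF, rt → 40 °C
Reagents that add atoms: none
Why: Fluoride cleaves both the O–Si bond at C19 and the C(sp)–Si bond in one operation while the acetonide is inert.

Step 9
Reactants: 18 the alkynol
Product: 20 (2S,15E)-16-iodo-1-[(4S,6R)-2,2,6-trimethyl-1,3-dioxan-4-yl]hexadec-15-en-2-ol, via bis-zirconated alkenylzirconocene 19 (not isolated)
Conditions: Cp2Zr(H)Cl (2.5 equiv), THF, rt; then I2, 0 °C
Reagents that add atoms: iodine, II
Why: Hydrozirconation (syn addition of Zr–H with zirconium at the terminal carbon) followed by iodinolysis with retention should give the (E)-vinyl iodide, the extra equivalent of hydride being consumed by the free hydroxyl.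

Step 10
Reactants: 21 tert-butyldimethyl(prop-2-yn-1-yloxy)silane
Product: 23 4-[(tert-butyldimethylsilyl)oxy]but-2-ynoic acid, via lithium acetylide 22 (not isolated)
Conditions: n-BuLi, THF, −78 °C; CO2; cold 1 M HCl to pH 3
Reagents that add atoms: carbon dioxide, O=C=O
Why: Carboxylation of a lithium acetylide.

Step 11
Reactants: 20 the vinyl iodide alcohol; 23 4-[(tert-butyldimethylsilyl)oxy]but-2-ynoic acid
Product: 24 (2S,15E)-16-iodo-1-[(4R,6R)-2,2,6-trimethyl-1,3-dioxan-4-yl]hexadec-15-en-2-yl 4-[(tert-butyldimethylsilyl)oxy]but-2-ynoate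
Conditions: DCC, DMAP (cat.), CH2Cl2, 0 °C
Reagents that add atoms: none
Why: Steglich esterification acylates the C19 oxygen, so the C19 configuration is retained.

Step 12
Reactants: 24 the silyl ether ester
Product: 25 (2S,15E)-16-iodo-1-[(4R,6R)-2,2,6-trimethyl-1,3-dioxan-4-yl]hexadec-15-en-2-yl 4-hydroxybut-2-ynoate
Conditions: HF·pyridine, pyridine, THF, 0 °C → rt
Reagents that add atoms: none
Why: Pyridine-buffered HF cleaves the primary silyl ether while the acetonide, the vinyl iodide and the ynoate remain.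

Step 13
Reactants: 25 the propargylic alcohol
Product: 26 (2S,15E)-16-iodo-1-[(4R,6R)-2,2,6-trimethyl-1,3-dioxan-4-yl]hexadec-15-en-2-yl 4-oxobut-2-ynoate
Conditions: Dess–Martin periodinane, CH2Cl2, 0 °C → rt; used at once
Reagents that add atoms: none
Why: Dess–Martin oxidation gives the electrophilic ynal under non-basic conditions, and the alkyne geometry rules out any hemiacetal or lactone closure.

Step 14
Reactants: 26 the iodo-ynal ester
Product: 28 (4S,5E,19S)-4-hydroxy-19-{[(4R,6R)-2,2,6-trimethyl-1,3-dioxan-4-yl]methyl}nonadec-5-en-2-yn-19-olide, via alkenylchromium intermediate 27 (not isolated)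
Conditions: CrCl2 (5 equiv), (S)-N-[2-(4-isopropyl-4,5-dihydrooxazol-2-yl)-6-methylphenyl]methanesulfonamide (5.5 equiv), Et3N (5.5 equiv), NiCl2 (0.1 equiv), THF/MeCN, syringe-pump addition of 26 to 2 mM, rt
Reagents that add atoms: none
Why: Zerovalent nickel (from NiCl2 and CrCl2) inserts into the C5–I bond, the alkenyl group passes with retention of the E geometry to ligand-bound trivalent chromium, and this alkenylchromium adds 1,2 to the C4 aldehyde. The closest known reaction type is the asymmetric Nozaki–Hiyama–Kishi macrocyclisation of iodoalkenyl aldehydes with oxazoline–sulfonamide chromium complexes. The 20-membered ring closes by a 20-exo-trig attack on the carbonyl under pseudo-high dilution. The new C4 stereocentre is set by the chiral ligand on chromium (reagent control), because the nearest resident centre, C19, lies beyond the linear C1–C3 ynoate and cannot bias the face. The step needs chemoselectivity for the aldehyde over the ester carbonyl and the alkyne carbons, and cyclisation over oligomerisation; the aldehyde as the only electrophile that a non-basic alkenylchromium attacks, the single C–I bond and the slow addition should secure both. It exploits the C4(OH)–C5–C6 epoxy alcohol of the lactone ring, whose precursor is exactly the E-allylic alcohol that this coupling delivers.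

Step 15
Reactants: 28 the macrocyclic acetonide
Product: 29 (4S,5E,19S)-19-[(2R,4R)-2,4-dihydroxypentyl]-4-hydroxynonadec-5-en-2-yn-19-olide
Conditions: PPTS (cat.), MeOH, rt
Reagents that add atoms: none
Why: Mild acid-catalysed transketalisation to methanol removes the acetonide before the acid-sensitive oxirane exists.

Step 16
Reactants: 29 the enyne triol
Product: 30 (4R,5S,6S,19S)-19-[(2R,4R)-2,4-dihydroxypentyl]-5,6-epoxy-4-hydroxynonadec-2-yn-19-olide
Conditions: L-fructose-derived Shi ketone (1,2:4,5-di-O-isopropylidene-β-L-erythro-2,3-hexodiulo-2,6-pyranose, 3 equiv), KHSO5 (as 2KHSO5·KHSO4·K2SO4), NaHCO3, MeCN/aq. Na2EDTA, 0 °C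
Reagents that add atoms: potassium peroxymonosulfate, [K+].[O-]S(=O)(=O)OO
Why: Shi epoxidation, in which the chiral dioxirane adds oxygen to one face of the E C5=C6 alkene through a spiro transition state (reagent control), should give the (5S,6S) trans-oxirane syn to the C4 hydroxyl, the diastereomer that titanium- or vanadium-directed epoxidation (anti-selective) would not give, while the electron-poor alkyne is left alone.

Step 17
Reactants: 30 the epoxy ynoate
Product: 31 (2Z,4R,5S,6S,19S)-19-[(2R,4R)-2,4-dihydroxypentyl]-5,6-epoxy-4-hydroxynonadec-2-en-19-olide (CNP0461152.1)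
Conditions: H2 (1 atm), Pd/CaCO3 poisoned with Pb(OAc)2, quinoline, EtOAc, 0 °C → rt
Reagents that add atoms: none
Why: Lindlar semi-hydrogenation adds H2 syn to the ynoate to give the Z-enoate under neutral conditions, so the γ-hydroxy Z-enoate is formed last and is not exposed to acid or base.

**Compound list**

1 | (triisopropylsilyl)acetylene | C#C[Si](C(C)C)(C(C)C)C(C)C | starting material
2 | 1,11-dibromoundecane | BrCCCCCCCCCCCBr | starting material
3 | lithium (triisopropylsilyl)acetylide | [Li]C#C[Si](C(C)C)(C(C)C)C(C)C | intermediate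
4 | (13-bromotridec-1-yn-1-yl)triisopropylsilane | BrCCCCCCCCCCCC#C[Si](C(C)C)(C(C)C)C(C)C | intermediate
5 | (S)-epichlorohydrin, (2S)-2-(chloromethyl)oxirane | ClC[C@@H]1CO1 | starting material
6 | [13-(triisopropylsilyl)tridec-12-yn-1-yl]magnesium bromide | Br[Mg]CCCCCCCCCCCC#C[Si](C(C)C)(C(C)C)C(C)C | intermediate
7 | (2S)-1-chloro-16-(triisopropylsilyl)hexadec-15-yn-2-ol | ClC[C@@H](O)CCCCCCCCCCCCC#C[Si](C(C)C)(C(C)C)C(C)C | intermediate
8 | (2S)-2-[14-(triisopropylsilyl)tetradec-13-yn-1-yl]oxirane | O1C[C@@H]1CCCCCCCCCCCCC#C[Si](C(C)C)(C(C)C)C(C)C | intermediate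
9 | 2-(tert-butyldimethylsilyl)-1,3-dithiane | CC(C)(C)[Si](C)(C)C1SCCCS1 | starting material
10 | (R)-propylene oxide, (2R)-2-methyloxirane | C[C@@H]1CO1 | starting material
11 | 2-lithio-2-(tert-butyldimethylsilyl)-1,3-dithiane | CC(C)(C)[Si](C)(C)C1([Li])SCCCS1 | intermediate
12 | lithium (2S)-1-[2-(tert-butyldimethylsilyl)-1,3-dithian-2-yl]-16-(triisopropylsilyl)hexadec-15-yn-2-olate | CC(C)(C)[Si](C)(C)C1(SCCCS1)C[C@@H](O[Li])CCCCCCCCCCCCC#C[Si](C(C)C)(C(C)C)C(C)C | intermediate
13 | {2-[(2S)-2-(tert-butyldimethylsilyloxy)-16-(triisopropylsilyl)hexadec-15-yn-1-yl]-1,3-dithian-2-yl}lithium | [Li]C1(SCCCS1)C[C@@H](O[Si](C)(C)C(C)(C)C)CCCCCCCCCCCCC#C[Si](C(C)C)(C(C)C)C(C)C | intermediate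
14 | (2R)-1-{2-[(2S)-2-(tert-butyldimethylsilyloxy)-16-(triisopropylsilyl)hexadec-15-yn-1-yl]-1,3-dithian-2-yl}propan-2-ol | C[C@@H](O)CC1(SCCCS1)C[C@@H](O[Si](C)(C)C(C)(C)C)CCCCCCCCCCCCC#C[Si](C(C)C)(C(C)C)C(C)C | intermediate
15 | (2R,6S)-6-(tert-butyldimethylsilyloxy)-2-hydroxy-20-(triisopropylsilyl)icos-19-yn-4-one | C[C@@H](O)CC(=O)C[C@@H](O[Si](C)(C)C(C)(C)C)CCCCCCCCCCCCC#C[Si](C(C)C)(C(C)C)C(C)C | intermediate
16 | (2R,4R,6S)-6-(tert-butyldimethylsilyloxy)-20-(triisopropylsilyl)icos-19-yne-2,4-diol | C[C@@H](O)C[C@@H](O)C[C@@H](O[Si](C)(C)C(C)(C)C)CCCCCCCCCCCCC#C[Si](C(C)C)(C(C)C)C(C)C | intermediate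
17 | tert-butyldimethyl{[(2S)-1-[(4R,6R)-2,2,6-trimethyl-1,3-dioxan-4-yl]-16-(triisopropylsilyl)hexadec-15-yn-2-yl]oxy}silane | C[C@@H]1C[C@@H](OC(C)(C)O1)C[C@@H](O[Si](C)(C)C(C)(C)C)CCCCCCCCCCCCC#C[Si](C(C)C)(C(C)C)C(C)C | intermediate
18 | (2S)-1-[(4S,6R)-2,2,6-trimethyl-1,3-dioxan-4-yl]hexadec-15-yn-2-ol | C[C@@H]1C[C@@H](OC(C)(C)O1)C[C@@H](O)CCCCCCCCCCCCC#C | intermediate
19 | (E)-alkenylzirconocene chloride of 18 with the C19 oxygen bound as zirconocene chloride alkoxide | C[C@@H]1C[C@@H](OC(C)(C)O1)C[C@@H](O[Zr](Cl)(C2C=CC=C2)C2C=CC=C2)CCCCCCCCCCCC/C=C/[Zr](Cl)(C2C=CC=C2)C2C=CC=C2 | intermediate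
20 | (2S,15E)-16-iodo-1-[(4S,6R)-2,2,6-trimethyl-1,3-dioxan-4-yl]hexadec-15-en-2-ol | C[C@@H]1C[C@@H](OC(C)(C)O1)C[C@@H](O)CCCCCCCCCCCC/C=C/I | intermediate
21 | tert-butyldimethyl(prop-2-yn-1-yloxy)silane | C#CCO[Si](C)(C)C(C)(C)C | starting material
22 | lithium 3-(tert-butyldimethylsilyloxy)prop-1-yn-1-ide | [Li]C#CCO[Si](C)(C)C(C)(C)C | intermediate
23 | 4-[(tert-butyldimethylsilyl)oxy]but-2-ynoic acid | OC(=O)C#CCO[Si](C)(C)C(C)(C)C | intermediate
24 | (2S,15E)-16-iodo-1-[(4R,6R)-2,2,6-trimethyl-1,3-dioxan-4-yl]hexadec-15-en-2-yl 4-[(tert-butyldimethylsilyl)oxy]but-2-ynoate | C[C@@H]1C[C@@H](OC(C)(C)O1)C[C@@H](OC(=O)C#CCO[Si](C)(C)C(C)(C)C)CCCCCCCCCCCC/C=C/I | intermediate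
25 | (2S,15E)-16-iodo-1-[(4R,6R)-2,2,6-trimethyl-1,3-dioxan-4-yl]hexadec-15-en-2-yl 4-hydroxybut-2-ynoate | C[C@@H]1C[C@@H](OC(C)(C)O1)C[C@@H](OC(=O)C#CCO)CCCCCCCCCCCC/C=C/I | intermediate
26 | (2S,15E)-16-iodo-1-[(4R,6R)-2,2,6-trimethyl-1,3-dioxan-4-yl]hexadec-15-en-2-yl 4-oxobut-2-ynoate | C[C@@H]1C[C@@H](OC(C)(C)O1)C[C@@H](OC(=O)C#CC=O)CCCCCCCCCCCC/C=C/I | intermediate
27 | (E)-alkenylchromium dichloride derived from 26 (chiral ligand on chromium omitted) | C[C@@H]1C[C@@H](OC(C)(C)O1)C[C@@H](OC(=O)C#CC=O)CCCCCCCCCCCC/C=C/[Cr](Cl)Cl | intermediate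
28 | (4S,5E,19S)-4-hydroxy-19-{[(4R,6R)-2,2,6-trimethyl-1,3-dioxan-4-yl]methyl}nonadec-5-en-2-yn-19-olide | C[C@@H]1C[C@@H](OC(C)(C)O1)C[C@@H]2CCCCCCCCCCCC/C=C/[C@H](O)C#CC(=O)O2 | intermediate
29 | (4S,5E,19S)-19-[(2R,4R)-2,4-dihydroxypentyl]-4-hydroxynonadec-5-en-2-yn-19-olide | C[C@@H](O)C[C@@H](O)C[C@@H]1CCCCCCCCCCCC/C=C/[C@H](O)C#CC(=O)O1 | intermediate
30 | (4R,5S,6S,19S)-19-[(2R,4R)-2,4-dihydroxypentyl]-5,6-epoxy-4-hydroxynonadec-2-yn-19-olide | C[C@@H](O)C[C@@H](O)C[C@@H]1CCCCCCCCCCCC[C@@H]2O[C@H]2[C@H](O)C#CC(=O)O1 | intermediate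
31 | (2Z,4R,5S,6S,19S)-19-[(2R,4R)-2,4-dihydroxypentyl]-5,6-epoxy-4-hydroxynonadec-2-en-19-olide (CNP0461152.1) | C[C@@H](O)C[C@@H](O)C[C@@H]1CCCCCCCCCCCC[C@@H]2O[C@H]2[C@H](O)/C=C\C(=O)O1 | target

**Step count.** Total: 17 steps. Longest linear sequence: 16 steps (steps 1–9 and 11–17; step 10 is a one-step side branch).

**Steps most likely to fail**

1. Step 14. The electron-poor ynal/ynoate may be reduced by single-electron transfer from divalent chromium before the alkenyl group is delivered, intermolecular coupling may compete with ring closure, and the ligand may discriminate the aldehyde faces poorly. Fallback, setting out from 20 and coming back at 28: the C4–C5 bond is made intermolecularly and the ring is closed at the lactone instead. Compound 20 is coupled under the same CrCl2/NiCl2/ligand conditions with commercial 3-(trimethylsilyl)prop-2-ynal, an ynal without the ester acceptor, to give (3S,4E,18S)-1-(trimethylsilyl)-19-[(4S,6R)-2,2,6-trimethyl-1,3-dioxan-4-yl]nonadec-4-en-1-yne-3,18-diol F1. K2CO3 in MeOH removes the C-silyl group and gives the terminal alkyne (3S,4E,18S)-19-[(4S,6R)-2,2,6-trimethyl-1,3-dioxan-4-yl]nonadec-4-en-1-yne-3,18-diol F2. Triple deprotonation with n-BuLi in THF at −78 °C and trapping with CO2 gives the seco acid (4S,5E,19S)-4,19-dihydroxy-20-[(4S,6R)-2,2,6-trimethyl-1,3-dioxan-4-yl]icos-5-en-2-ynoic acid F3. Yamaguchi macrolactonisation (2,4,6-trichlorobenzoyl chloride, Et3N, then DMAP, toluene, high dilution) closes the lactone at the C19 hydroxyl, since the C4 hydroxyl cannot reach C1 across the linear alkyne, and gives 28.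

2. Step 16. The dioxirane may show poor facial selectivity if the C4 centre is mismatched with the catalyst, the γ-hydroxy ynoate may isomerise or be attacked at the buffer pH, and free secondary alcohols may be oxidised slowly. Fallback, setting out from 26 and coming back at 30: a hydroxyl-directed titanium epoxidation of the C4 epimer followed by inversion replaces the reagent-controlled dioxirane. Compound 26 is cyclised as in step 14 but with the antipodal (R) ligand to give the C4-epimeric macrocycle (4R,5E,19S)-4-hydroxy-19-{[(4R,6R)-2,2,6-trimethyl-1,3-dioxan-4-yl]methyl}nonadec-5-en-2-yn-19-olide F4. Sharpless epoxidation (Ti(OiPr)4, L-(+)-diisopropyl tartrate, t-BuOOH, CH2Cl2, −20 °C; matched, anti-selective) gives the (4S,5S,6S)-epoxy alcohol acetonide F5, which already carries the (5S,6S) oxirane. Mitsunobu inversion at C4 with chloroacetic acid (PPh3, DIAD, THF) gives the (4R)-chloroacetate F6. Thiourea with NaHCO3 in EtOH removes the chloroacetyl group and gives the (4R,5S,6S)-epoxy alcohol acetonide F7. PPTS in MeOH then removes the acetonide and gives 30.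

3. Step 17. Hydrogenation may run on to the saturated lactone, and the free γ-hydroxy Z-enoate may lactonise to a butenolide with opening of the macrocycle on the catalyst or during purification. Fallback, setting out from 30 and coming back at 31: the three hydroxyls are capped before the alkyne is reduced. Compound 30 is silylated (Et3SiOTf, 2,6-lutidine, CH2Cl2, −78 °C) to the tris(triethylsilyl) ether of 30 F8. Semi-hydrogenation over Pd/CaCO3 poisoned with Pb(OAc)2 gives the tris(triethylsilyl) ether of 31 F9, in which the C4 oxygen cannot attack the ester. Pyridine-buffered HF·pyridine in THF at 0 °C then releases 31.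

Further compounds
F1 | step 14 | (3S,4E,18S)-1-(trimethylsilyl)-19-[(4S,6R)-2,2,6-trimethyl-1,3-dioxan-4-yl]nonadec-4-en-1-yne-3,18-diol | C[C@@H]1C[C@@H](OC(C)(C)O1)C[C@@H](O)CCCCCCCCCCCC/C=C/[C@H](O)C#C[Si](C)(C)C
F2 | step 14 | (3S,4E,18S)-19-[(4S,6R)-2,2,6-trimethyl-1,3-dioxan-4-yl]nonadec-4-en-1-yne-3,18-diol | C[C@@H]1C[C@@H](OC(C)(C)O1)C[C@@H](O)CCCCCCCCCCCC/C=C/[C@H](O)C#C
F3 | step 14 | (4S,5E,19S)-4,19-dihydroxy-20-[(4S,6R)-2,2,6-trimethyl-1,3-dioxan-4-yl]icos-5-en-2-ynoic acid | C[C@@H]1C[C@@H](OC(C)(C)O1)C[C@@H](O)CCCCCCCCCCCC/C=C/[C@H](O)C#CC(=O)O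
F4 | step 16 | (4R,5E,19S)-4-hydroxy-19-{[(4R,6R)-2,2,6-trimethyl-1,3-dioxan-4-yl]methyl}nonadec-5-en-2-yn-19-olide | C[C@@H]1C[C@@H](OC(C)(C)O1)C[C@@H]2CCCCCCCCCCCC/C=C/[C@@H](O)C#CC(=O)O2
F5 | step 16 | (4S,5S,6S,19S)-5,6-epoxy-4-hydroxy-19-{[(4R,6R)-2,2,6-trimethyl-1,3-dioxan-4-yl]methyl}nonadec-2-yn-19-olide | C[C@@H]1C[C@@H](OC(C)(C)O1)C[C@@H]2CCCCCCCCCCCC[C@@H]3O[C@H]3[C@@H](O)C#CC(=O)O2
F6 | step 16 | (4R,5R,6S,19S)-4-(chloroacetoxy)-5,6-epoxy-19-{[(4R,6R)-2,2,6-trimethyl-1,3-dioxan-4-yl]methyl}nonadec-2-yn-19-olide | C[C@@H]1C[C@@H](OC(C)(C)O1)C[C@@H]2CCCCCCCCCCCC[C@@H]3O[C@H]3[C@H](OC(=O)CCl)C#CC(=O)O2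
F7 | step 16 | (4R,5S,6S,19S)-5,6-epoxy-4-hydroxy-19-{[(4R,6R)-2,2,6-trimethyl-1,3-dioxan-4-yl]methyl}nonadec-2-yn-19-olide | C[C@@H]1C[C@@H](OC(C)(C)O1)C[C@@H]2CCCCCCCCCCCC[C@@H]3O[C@H]3[C@H](O)C#CC(=O)O2
F8 | step 17 | tris(triethylsilyl) ether of 30 at the C4, C21 and C23 oxygens | C[C@@H](O[Si](CC)(CC)CC)C[C@@H](O[Si](CC)(CC)CC)C[C@@H]1CCCCCCCCCCCC[C@@H]2O[C@H]2[C@H](O[Si](CC)(CC)CC)C#CC(=O)O1
F9 | step 17 | tris(triethylsilyl) ether of 31 at the C4, C21 and C23 oxygens | C[C@@H](O[Si](CC)(CC)CC)C[C@@H](O[Si](CC)(CC)CC)C[C@@H]1CCCCCCCCCCCC[C@@H]2O[C@H]2[C@H](O[Si](CC)(CC)CC)/C=C\C(=O)O1
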